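The autumn run held target at 0.4% after 4.00 h and 2.1% after 8.00 h, against a scatter of 0.3 percentage points.

| setting | autumn | flask |
|---|---|---|
| substrate | 0.075 M (fed, over 8.0 h) | 0.050 M (fed, over 8.0 h) |
| coupling partner | 1 equiv | 1.00 equiv |
| protic impurity | 2.5 mM | 2.50 mM |
| remark | run made earlier; the fed solution adds 0.50 times the starting volume | the fed solution adds 0.50 times the starting volume |
| time |  | 3.0 d |

autumn run (percent of the substrate charged)

| time / h | target / % | substrate / % |
|---|---|---|
| 0.500 | 0.2 | 6.6 |
| 1.00 | 0 | 12.5 |
| 2.00 | 0 | 24.8 |
| 4.00 | 0.4 | 49.7 |
| 8.00 | 2.1 | 97.6 |

(each reading ± 0.3 percentage points)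

- every charge counts on the volume at the start, and the solution that is fed holds the whole dose
- steps under discussion: substrate + coupling partner + target -> 2 target; substrate + coupling partner -> target; coupling partner + protic impurity -> quenched reagent; target -> over-reaction product
- percentages count the whole charge, also what has not yet gone in

* concentration of target at 3.0 d, in M
* concentration of substrate at 3.0 d, in M

We reckon first what the charges allow. Each step that uses substrate uses one coupling partner, and the protic impurity uses one too, so once the impurity has reacted, [substrate] minus [coupling partner] stays fixed, both counted with the whole dose on the final volume. With the partner at 1.00 equiv, that difference in this flask is the impurity's charge spread over the final volume, 0.00167 M. This is the stranded substrate, what remains when the partner, the limiting reagent, is used up. Turned round, for the charges of this flask to leave no partner for target, the impurity would have to match the partner's charge, equal to the substrate's 0.050 M, and it stands at 2.50 mM, or 5.00% of that. Our reckoning therefore caps target in this flask, once the feed is in, at 0.0317 M.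

The forecast, calling autocatalysis “possible but poorly bounded”, gave 0.009 M target and 0.024 M substrate. The flask gives 0.0250 M target and 0.00829 M substrate.

    substrate + coupling partner + target → 2 target (k = 122 M⁻² h⁻¹)
    substrate + coupling partner → target (k = 0.0486 M⁻¹ h⁻¹)
    coupling partner + protic impurity → quenched reagent (k = 135 M⁻¹ h⁻¹)
    target → over-reaction product (k = 5.19 × 10⁻⁵ h⁻¹)

At 3.00 d this flask is not at rest: its 0.00829 M substrate stands above the stranded 0.00167 M, while substrate at 24.9% and partner at 19.9% differ by 5 points. The neighbour flask with 0.0010 M impurity has a stranded share of 2.00%, and its 22.6% substrate and 20.6% partner differ by 2 points. Ten times the time takes this flask's partner to 0.0697%, its target to 0.0306 M and its substrate to 0.00169 M, level with the stranded amount, while its over-reaction product climbs from 0.128% to 3.20%.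

All runs are calculated with made-up constants, noise included.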